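**Retrosynthetic overview**
1. The target is a 1,2-dioxane (O1, O2, C3, C4, C5, C6). The C4–C5 bond is the only ring bond that touches neither oxygen-bearing carbon, so it is cut as a C4=C5 alkene (ring-closing metathesis). This leaves an acyclic dialkyl peroxide whose C3 and C6, the carbons flanking the O–O link, are each set beforehand by stereospecific C–O substitution.
2. C3–O2 comes from SN2 displacement (inversion) of an (R)-allylic mesylate by a tertiary hydroperoxide. C6–O1 comes from perhydrolysis (inversion) at the tertiary carbon of a Sharpless (2S,3S)-epoxy alcohol, whose diol tail then becomes the C6 vinyl group by glycol cleavage and methylenation.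
3. The epoxy alcohol derives from (R)-citronellal, which supplies the side-chain methyl centre: ozonolysis, Wittig extension with the ylide from (5-bromopentyl)benzene, hydrogenation, alkyne formation, and methylalumination/hydroxymethylation.
4. Only one ring is formed, the 3,6-dihydro-1,2-dioxine, by metathesis. Diimide then sets C4, and desilylation and oxidation give the acid.

Key step: step 18

Remark: ring atoms are numbered O1, O2, C3 (two-carbon arm), C4 (methyl), C5, C6 (quaternary carbon) in all ring compounds, also where lowest-locant rules would number the ring the other way; commercial (R)-citronellal is taken as enantiomerically pure.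

**Route**

Step 1
Reactants: 1 (3R)-3,7-dimethyloct-6-enal [(R)-citronellal]
Product: 2 (6R)-8,8-dimethoxy-2,6-dimethyloct-2-ene
Conditions: HC(OMe)3, MeOH, pyridinium p-toluenesulfonate (cat.), rt
Reagents that add atoms: trimethyl orthoformate, COC(OC)OC; methanol, CO
Why: Acid-catalysed acetalisation with the orthoformate as water scavenger masks the aldehyde for the next steps, the mild catalyst should avoid carbonyl-ene cyclisation of citronellal, and the methyl-bearing stereocentre is not touched.

Step 2
Reactants: 2 (6R)-8,8-dimethoxy-2,6-dimethyloct-2-ene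
Product: 4 (4R)-6,6-dimethoxy-4-methylhexanal, via secondary ozonide 3 (not isolated)
Conditions: O3, CH2Cl2, –78 °C; then PPh3, –78 °C to rt
Reagents that add atoms: ozone, [O-][O+]=O
Why: Ozonolysis of the electron-rich trisubstituted alkene and reductive cleavage of the ozonide by the phosphine remove the isopropylidene carbon as acetone and leave the acetal intact.

Step 3
Reactants: 5 (5-bromopentyl)benzene
Product: 6 triphenyl(5-phenylpentyl)phosphonium bromide
Conditions: PPh3, MeCN, reflux
Reagents that add atoms: triphenylphosphine, c1ccc(cc1)P(c1ccccc1)c1ccccc1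
Why: SN2 quaternisation of the phosphine by the primary bromide gives the Wittig salt.

Step 4
Reactants: 4 (4R)-6,6-dimethoxy-4-methylhexanal; 6 triphenyl(5-phenylpentyl)phosphonium bromide
Product: 8 [(5Z,9R)-11,11-dimethoxy-9-methylundec-5-en-1-yl]benzene, via ylide triphenyl(5-phenylpentylidene)phosphorane 7 (not isolated)
Conditions: 6, NaN(SiMe3)2, THF, 0 °C; then 4, –78 °C to rt
Reagents that add atoms: none
Why: Wittig olefination with the non-stabilised ylide joins the phenylpentyl unit to the aldehyde, and the alkene geometry (expected mainly Z) does not matter because the double bond is hydrogenated next.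

Step 5
Reactants: 8 [(5Z,9R)-11,11-dimethoxy-9-methylundec-5-en-1-yl]benzene
Product: 10 (3R)-3-methyl-11-phenylundecanal, via saturated acetal 9 (not isolated)
Conditions: H2 (1 atm), Pd/C, EtOAc, rt; filter; then 1 M HCl, THF, rt
Reagents that add atoms: water, O
Why: Heterogeneous hydrogenation saturates the disubstituted alkene without touching arene or acetal, and acid hydrolysis of the dimethyl acetal then frees the aldehyde, whose stereocentre is β to the carbonyl and cannot epimerise.

Step 6
Reactants: 10 (3R)-3-methyl-11-phenylundecanal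
Product: 11 [(9R)-9-methyldodec-11-yn-1-yl]benzene
Conditions: dimethyl (1-diazo-2-oxopropyl)phosphonate, K2CO3, MeOH, 0 °C to rt
Reagents that add atoms: dimethyl (1-diazo-2-oxopropyl)phosphonate, CC(=O)C(=[N+]=[N-])P(=O)(OC)OC
Why: Ohira–Bestmann (Seyferth–Gilbert) homologation converts the aldehyde into the terminal alkyne with one added carbon under mild carbonate conditions.

Step 7
Reactants: 11 [(9R)-9-methyldodec-11-yn-1-yl]benzene
Product: 14 (2E,5R)-3,5-dimethyl-13-phenyltridec-2-en-1-ol, via alkenylalane 12 (not isolated), via lithium alkenylaluminate 13 (not isolated)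
Conditions: AlMe3, Cp2ZrCl2 (cat.), CH2Cl2, 0 °C to rt; evaporate; n-BuLi, THF/hexane, –78 °C; (CH2O)n, –78 °C to rt; aqueous work-up
Reagents that add atoms: trimethylaluminium, C[Al](C)C; paraformaldehyde (as formaldehyde), C=O
Why: Zirconium-catalysed Negishi carboalumination adds methyl and aluminium syn across the terminal alkyne with methyl on the internal carbon, and hydroxymethylation of the derived aluminate proceeds with retention, which fixes the E geometry of the trisubstituted allylic alcohol.

Step 8
Reactants: 14 (2E,5R)-3,5-dimethyl-13-phenyltridec-2-en-1-ol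
Product: 15 [(2S,3S)-3-methyl-3-[(2R)-2-methyl-10-phenyldecyl]oxiran-2-yl]methanol
Conditions: Ti(OiPr)4 (cat.), L-(+)-diisopropyl tartrate (cat.), t-BuOOH, 4 Å molecular sieves, CH2Cl2, –20 °C
Reagents that add atoms: tert-butyl hydroperoxide, CC(C)(C)OO
Why: Sharpless asymmetric epoxidation with the L-(+)-tartrate is expected to deliver oxygen to the alkene face that gives the (2S,3S)-epoxide, as for (E)-3-methylalk-2-en-1-ols in general, under reagent control that overrides the remote C5 methyl centre.

Step 9
Reactants: 15 [(2S,3S)-3-methyl-3-[(2R)-2-methyl-10-phenyldecyl]oxiran-2-yl]methanol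
Product: 16 (2S,3R,5R)-3-hydroperoxy-3,5-dimethyl-13-phenyltridecane-1,2-diol
Conditions: anhydrous H2O2 in Et2O (excess), H3PMo12O40 (cat.), rt
Reagents that add atoms: hydrogen peroxide, OO
Why: Acid-catalysed perhydrolysis of a trisubstituted epoxide opens the C–O bond at the more substituted carbon by backside attack, so the tertiary hydroperoxide should form with inversion at C3 of 15 (the future ring C6) while C2 keeps its configuration.

Step 10
Reactants: 17 propane-1,3-diol
Product: 18 3-{[tri(propan-2-yl)silyl]oxy}propan-1-ol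
Conditions: i-Pr3SiCl, imidazole, excess 17, CH2Cl2, 0 °C to rt
Reagents that add atoms: chlorotri(propan-2-yl)silane, CC(C)[Si](Cl)(C(C)C)C(C)C
Why: Statistical monosilylation of the symmetrical diol used in excess gives the mono silyl ether.

Step 11
Reactants: 18 3-{[tri(propan-2-yl)silyl]oxy}propan-1-ol
Product: 19 3-{[tri(propan-2-yl)silyl]oxy}propanal
Conditions: TEMPO (cat.), PhI(OAc)2, CH2Cl2, rt
Reagents that add atoms: none
Why: Nitroxyl-catalysed oxidation with the hypervalent iodine co-oxidant stops at the aldehyde and avoids base that could eliminate the β-silyloxy group.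

Step 12
Reactants: 19 3-{[tri(propan-2-yl)silyl]oxy}propanal; 20 isopropenylmagnesium bromide
Product: 21 rac-2-methyl-5-{[tri(propan-2-yl)silyl]oxy}pent-1-en-3-ol
Conditions: 20, THF, –78 to 0 °C; aqueous work-up
Reagents that add atoms: none
Why: 1,2-Addition of the alkenyl Grignard reagent to the aldehyde gives the racemic secondary allylic alcohol.

Step 13
Reactants: 21 rac-2-methyl-5-{[tri(propan-2-yl)silyl]oxy}pent-1-en-3-ol
Product: 22 (3R)-2-methyl-5-{[tri(propan-2-yl)silyl]oxy}pent-1-en-3-ol
Conditions: Ti(OiPr)4, L-(+)-diisopropyl tartrate, t-BuOOH (0.6 equiv), 4 Å molecular sieves, CH2Cl2, –20 °C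
Reagents that add atoms: none
Why: In the Sharpless kinetic resolution the L-(+)-tartrate catalyst epoxidises the S enantiomer of a secondary allylic alcohol much faster, so the unreacted R alcohol should be recovered enantiomerically enriched once conversion passes one half.

Step 14
Reactants: 22 (3R)-2-methyl-5-{[tri(propan-2-yl)silyl]oxy}pent-1-en-3-ol
Product: 23 (3R)-2-methyl-5-{[tri(propan-2-yl)silyl]oxy}pent-1-en-3-yl methanesulfonate
Conditions: (MeSO2)2O, Et3N, CH2Cl2, –30 °C; cold aqueous work-up, used at once
Reagents that add atoms: methanesulfonic anhydride, CS(=O)(=O)OS(C)(=O)=O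
Why: O-Sulfonylation with the anhydride at low temperature gives the allylic mesylate with retention at carbon and without chloride ion that could cause allylic substitution.

Step 15
Reactants: 16 (2S,3R,5R)-3-hydroperoxy-3,5-dimethyl-13-phenyltridecane-1,2-diol; 23 (3R)-2-methyl-5-{[tri(propan-2-yl)silyl]oxy}pent-1-en-3-yl methanesulfonate
Product: 25 (2S,3R,5R)-3,5-dimethyl-3-{[(3S)-2-methyl-5-{[tri(propan-2-yl)silyl]oxy}pent-1-en-3-yl]peroxy}-13-phenyltridecane-1,2-diol, via caesium alkylperoxide 24 (not isolated)
Conditions: 16, Cs2CO3, DMF, 0 °C; then 23, 0 °C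
Reagents that add atoms: none
Why: SN2 O-alkylation of the caesium alkylperoxide (more acidic than the diol hydroxyls and more nucleophilic through the α-effect) on the secondary allylic mesylate should form the dialkyl peroxide with inversion, turning the R mesylate carbon into the S-configured future C3.

Step 16
Reactants: 25 (2S,3R,5R)-3,5-dimethyl-3-{[(3S)-2-methyl-5-{[tri(propan-2-yl)silyl]oxy}pent-1-en-3-yl]peroxy}-13-phenyltridecane-1,2-diol
Product: 26 (2R,4R)-2,4-dimethyl-2-{[(3S)-2-methyl-5-{[tri(propan-2-yl)silyl]oxy}pent-1-en-3-yl]peroxy}-12-phenyldodecanal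
Conditions: NaIO4, THF/pH 7 buffer, 0 °C to rt
Reagents that add atoms: none
Why: Periodate glycol cleavage removes C1 as formaldehyde and unmasks an aldehyde on the quaternary peroxy carbon, which has no α-hydrogen and so can neither epimerise nor fragment in the Kornblum–DeLaMare sense.

Step 17
Reactants: 26 (2R,4R)-2,4-dimethyl-2-{[(3S)-2-methyl-5-{[tri(propan-2-yl)silyl]oxy}pent-1-en-3-yl]peroxy}-12-phenyldodecanal
Product: 27 (3S)-2-methyl-5-{[tri(propan-2-yl)silyl]oxy}pent-1-en-3-yl (3R,5R)-3,5-dimethyl-13-phenyltridec-1-en-3-yl peroxide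
Conditions: Ph3PCH3Br, KN(SiMe3)2, THF, 0 °C; then 26, –78 to 0 °C
Reagents that add atoms: methyltriphenylphosphonium bromide, [Br-].C[P+](c1ccccc1)(c1ccccc1)c1ccccc1
Why: Wittig methylenation of the non-enolisable aldehyde at low temperature should install the C6 vinyl group faster than the ylide attacks the dialkyl peroxide or deprotonates the C3–H bond.

Step 18
Reactants: 27 (3S)-2-methyl-5-{[tri(propan-2-yl)silyl]oxy}pent-1-en-3-yl (3R,5R)-3,5-dimethyl-13-phenyltridec-1-en-3-yl peroxide
Product: 28 (3S,6R)-4,6-dimethyl-6-[(2R)-2-methyl-10-phenyldecyl]-3-(2-{[tri(propan-2-yl)silyl]oxy}ethyl)-3,6-dihydro-1,2-dioxine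
Conditions: second-generation Grubbs catalyst (SIMes)(PCy3)Cl2Ru=CHPh (cat.), CH2Cl2 (high dilution), 40 °C, argon sparge
Reagents that add atoms: none
Why: The ruthenium benzylidene exchanges onto the monosubstituted vinyl group at C6 by [2+2] cycloaddition and cycloreversion, the new alkylidene adds intramolecularly to the 1,1-disubstituted alkene on C3, and cycloreversion of that ruthenacyclobutane forms the C4=C5 bond and returns a ruthenium methylidene, the two terminal CH2 groups leaving as ethene. The closest known reaction type is ring-closing metathesis of bis-allylic dialkyl peroxides to 3,6-dihydro-1,2-dioxines. The six-membered ring (O1, O2, C3, C4, C5, C6) closes by joining the two alkene carbons that are each allylic to a peroxide oxygen, so no other ring size is open to this diene. No stereocentre is created, and C3 (S) and C6 (R) are carried in unchanged because neither C–O bond takes part. The step needs chemoselectivity for the two alkenes over the O–O bond and the C3–H bond, which the ruthenium carbene (tolerant of dialkyl peroxides) should provide, while high dilution and removal of ethene favour cyclisation over cross-metathesis.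

Step 19
Reactants: 28 (3S,6R)-4,6-dimethyl-6-[(2R)-2-methyl-10-phenyldecyl]-3-(2-{[tri(propan-2-yl)silyl]oxy}ethyl)-3,6-dihydro-1,2-dioxine
Product: 29 (3S,4S,6R)-4,6-dimethyl-6-[(2R)-2-methyl-10-phenyldecyl]-3-(2-{[tri(propan-2-yl)silyl]oxy}ethyl)-1,2-dioxane
Conditions: KO2CN=NCO2K (large excess, in portions), AcOH, MeOH/CH2Cl2, 0 °C to rt
Reagents that add atoms: none
Why: Concerted syn transfer of two hydrogens from diimide, which leaves O–O bonds untouched, is expected on the face of the C4=C5 alkene that carries only the C6 methyl, opposite the cis C3 and C6 side arms, which places the C4 methyl cis to the C3 arm (4S).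

Step 20
Reactants: 29 (3S,4S,6R)-4,6-dimethyl-6-[(2R)-2-methyl-10-phenyldecyl]-3-(2-{[tri(propan-2-yl)silyl]oxy}ethyl)-1,2-dioxane
Product: 30 2-[(3S,4S,6R)-4,6-dimethyl-6-[(2R)-2-methyl-10-phenyldecyl]-1,2-dioxan-3-yl]ethan-1-ol
Conditions: Bu4NF, AcOH, THF, 0 °C to rt
Reagents that add atoms: none
Why: Fluoride cleaves the Si–O bond of the primary silyl ether, and the acetic acid buffer keeps the medium from becoming basic enough to remove the C3–H next to the peroxide.

Step 21
Reactants: 30 2-[(3S,4S,6R)-4,6-dimethyl-6-[(2R)-2-methyl-10-phenyldecyl]-1,2-dioxan-3-yl]ethan-1-ol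
Product: 32 2-[(3S,4S,6R)-4,6-dimethyl-6-[(2R)-2-methyl-10-phenyldecyl]-1,2-dioxan-3-yl]acetic acid, via peroxy aldehyde 31 (not isolated)
Conditions: TEMPO (cat.), PhI(OAc)2, MeCN/H2O, rt
Reagents that add atoms: water, O
Why: Nitroxyl-catalysed oxidation in aqueous acetonitrile takes the primary alcohol through the aldehyde hydrate to the carboxylic acid under mildly acidic conditions that should neither reduce the peroxide nor trigger β-elimination of the peroxy group.

**Compound list**
1 | (3R)-3,7-dimethyloct-6-enal [(R)-citronellal] | C[C@H](CCC=C(C)C)CC=O | starting material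
2 | (6R)-8,8-dimethoxy-2,6-dimethyloct-2-ene | C[C@H](CCC=C(C)C)CC(OC)OC | intermediate
3 | 3-[(3R)-5,5-dimethoxy-3-methylpentyl]-5,5-dimethyl-1,2,4-trioxolane (secondary ozonide, both epimers at the ring CH) | C[C@H](CCC1OOC(C)(C)O1)CC(OC)OC | intermediate
4 | (4R)-6,6-dimethoxy-4-methylhexanal | C[C@H](CCC=O)CC(OC)OC | intermediate
5 | (5-bromopentyl)benzene | BrCCCCCc1ccccc1 | starting material
6 | triphenyl(5-phenylpentyl)phosphonium bromide | [Br-].c1ccc(cc1)CCCCC[P+](c1ccccc1)(c1ccccc1)c1ccccc1 | intermediate
7 | triphenyl(5-phenylpentylidene)phosphorane | c1ccc(cc1)CCCCC=P(c1ccccc1)(c1ccccc1)c1ccccc1 | intermediate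
8 | [(5Z,9R)-11,11-dimethoxy-9-methylundec-5-en-1-yl]benzene | C[C@H](CC/C=C\CCCCc1ccccc1)CC(OC)OC | intermediate
9 | [(9R)-11,11-dimethoxy-9-methylundecyl]benzene | C[C@H](CCCCCCCCc1ccccc1)CC(OC)OC | intermediate
10 | (3R)-3-methyl-11-phenylundecanal | C[C@H](CCCCCCCCc1ccccc1)CC=O | intermediate
11 | [(9R)-9-methyldodec-11-yn-1-yl]benzene | C[C@H](CCCCCCCCc1ccccc1)CC#C | intermediate
12 | [(1E,4R)-2,4-dimethyl-12-phenyldodec-1-en-1-yl]dimethylaluminium | C[C@H](CCCCCCCCc1ccccc1)C/C(C)=C/[Al](C)C | intermediate
13 | lithium butyl[(1E,4R)-2,4-dimethyl-12-phenyldodec-1-en-1-yl]dimethylaluminate | [Li+].C[C@H](CCCCCCCCc1ccccc1)C/C(C)=C/[Al-](C)(C)CCCC | intermediate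
14 | (2E,5R)-3,5-dimethyl-13-phenyltridec-2-en-1-ol | C[C@H](CCCCCCCCc1ccccc1)C/C(C)=C/CO | intermediate
15 | [(2S,3S)-3-methyl-3-[(2R)-2-methyl-10-phenyldecyl]oxiran-2-yl]methanol | C[C@H](CCCCCCCCc1ccccc1)C[C@]1(C)O[C@H]1CO | intermediate
16 | (2S,3R,5R)-3-hydroperoxy-3,5-dimethyl-13-phenyltridecane-1,2-diol | C[C@H](CCCCCCCCc1ccccc1)C[C@](OO)(C)[C@@H](O)CO | intermediate
17 | propane-1,3-diol | OCCCO | starting material
18 | 3-{[tri(propan-2-yl)silyl]oxy}propan-1-ol | OCCCO[Si](C(C)C)(C(C)C)C(C)C | intermediate
19 | 3-{[tri(propan-2-yl)silyl]oxy}propanal | O=CCCO[Si](C(C)C)(C(C)C)C(C)C | intermediate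
20 | isopropenylmagnesium bromide (prop-1-en-2-ylmagnesium bromide) | C=C(C)[Mg]Br | starting material
21 | rac-2-methyl-5-{[tri(propan-2-yl)silyl]oxy}pent-1-en-3-ol | C=C(C)C(O)CCO[Si](C(C)C)(C(C)C)C(C)C | intermediate
22 | (3R)-2-methyl-5-{[tri(propan-2-yl)silyl]oxy}pent-1-en-3-ol | C=C(C)[C@H](O)CCO[Si](C(C)C)(C(C)C)C(C)C | intermediate
23 | (3R)-2-methyl-5-{[tri(propan-2-yl)silyl]oxy}pent-1-en-3-yl methanesulfonate | C=C(C)[C@H](OS(C)(=O)=O)CCO[Si](C(C)C)(C(C)C)C(C)C | intermediate
24 | caesium (2S,3R,5R)-1,2-dihydroxy-3,5-dimethyl-13-phenyltridecan-3-yl peroxide (caesium salt of 16) | [Cs+].C[C@H](CCCCCCCCc1ccccc1)C[C@](O[O-])(C)[C@@H](O)CO | intermediate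
25 | (2S,3R,5R)-3,5-dimethyl-3-{[(3S)-2-methyl-5-{[tri(propan-2-yl)silyl]oxy}pent-1-en-3-yl]peroxy}-13-phenyltridecane-1,2-diol | C[C@H](CCCCCCCCc1ccccc1)C[C@](OO[C@@H](CCO[Si](C(C)C)(C(C)C)C(C)C)C(C)=C)(C)[C@@H](O)CO | intermediate
26 | (2R,4R)-2,4-dimethyl-2-{[(3S)-2-methyl-5-{[tri(propan-2-yl)silyl]oxy}pent-1-en-3-yl]peroxy}-12-phenyldodecanal | C[C@H](CCCCCCCCc1ccccc1)C[C@](OO[C@@H](CCO[Si](C(C)C)(C(C)C)C(C)C)C(C)=C)(C)C=O | intermediate
27 | (3S)-2-methyl-5-{[tri(propan-2-yl)silyl]oxy}pent-1-en-3-yl (3R,5R)-3,5-dimethyl-13-phenyltridec-1-en-3-yl peroxide | C[C@H](CCCCCCCCc1ccccc1)C[C@](OO[C@@H](CCO[Si](C(C)C)(C(C)C)C(C)C)C(C)=C)(C)C=C | intermediate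
28 | (3S,6R)-4,6-dimethyl-6-[(2R)-2-methyl-10-phenyldecyl]-3-(2-{[tri(propan-2-yl)silyl]oxy}ethyl)-3,6-dihydro-1,2-dioxine | C[C@H](CCCCCCCCc1ccccc1)C[C@]1(C)C=C(C)[C@H](CCO[Si](C(C)C)(C(C)C)C(C)C)OO1 | intermediate
29 | (3S,4S,6R)-4,6-dimethyl-6-[(2R)-2-methyl-10-phenyldecyl]-3-(2-{[tri(propan-2-yl)silyl]oxy}ethyl)-1,2-dioxane | C[C@H](CCCCCCCCc1ccccc1)C[C@]1(C)C[C@H](C)[C@H](CCO[Si](C(C)C)(C(C)C)C(C)C)OO1 | intermediate
30 | 2-[(3S,4S,6R)-4,6-dimethyl-6-[(2R)-2-methyl-10-phenyldecyl]-1,2-dioxan-3-yl]ethan-1-ol | C[C@H](CCCCCCCCc1ccccc1)C[C@]1(C)C[C@H](C)[C@H](CCO)OO1 | intermediate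
31 | 2-[(3S,4S,6R)-4,6-dimethyl-6-[(2R)-2-methyl-10-phenyldecyl]-1,2-dioxan-3-yl]acetaldehyde | C[C@H](CCCCCCCCc1ccccc1)C[C@]1(C)C[C@H](C)[C@H](CC=O)OO1 | intermediate
32 | 2-[(3S,4S,6R)-4,6-dimethyl-6-[(2R)-2-methyl-10-phenyldecyl]-1,2-dioxan-3-yl]acetic acid (CNP0342712.1) | C[C@H](CCCCCCCCc1ccccc1)C[C@]1(C)C[C@H](C)[C@H](CC(=O)O)OO1 | target

**Step count and risks**
Total: 21 steps. Longest linear sequence: 15 steps (steps 1, 2, 4–9 and 15–21, from (R)-citronellal).

Steps most likely to fail:

Step 15 (peroxide alkylation). Direct SN2 displacement at the secondary allylic carbon of 23 by the hindered caesium alkylperoxide may be outrun by SN2′ attack at the terminal methylene, by E2 elimination to the diene, or by base-induced fragmentation of the β-hydroxy hydroperoxide. The fallback reverses the roles of the partners. It sets out from mesylate 23, which is treated with a large excess of H2O2 and KOH in THF/MeOH at 0 °C, so that the small, weakly basic hydroperoxide anion displaces the mesylate with inversion to give (3S)-2-methyl-5-{[tri(propan-2-yl)silyl]oxy}pent-1-en-3-yl hydroperoxide F1. F1 then takes the place of H2O2 in the H3PMo12O40-catalysed opening of epoxy alcohol 15 at its tertiary carbon (Et2O, rt, inversion as in step 9). This comes back to the route at peroxide diol 25, with 16 and 24 bypassed.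

Step 18 (ring-closing metathesis). Slow loading of the catalyst on the vinyl group at the quaternary C6 and slow closure onto the 1,1-disubstituted alkene may leave time for catalyst decomposition, alkene isomerisation or ruthenium-induced O–O cleavage. The fallback is a relay metathesis that sets out from aldehyde 26. Wittig reaction with the ylide from (hex-5-en-1-yl)triphenylphosphonium bromide and KN(SiMe3)2 gives the relay triene (3S)-2-methyl-5-{[tri(propan-2-yl)silyl]oxy}pent-1-en-3-yl (6Z,8R,10R)-8,10-dimethyl-18-phenyloctadeca-1,6-dien-8-yl peroxide F2. The second-generation Grubbs catalyst then loads on the unhindered terminal alkene, expels cyclopentene to place the alkylidene on the carbon attached to C6, and closes onto the isopropenyl group. This comes back to the route at dihydrodioxine 28.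

Step 19 (diimide reduction). Hydrogen transfer to the trisubstituted C4=C5 alkene next to the quaternary C6 may be slow, and discrimination between the face with the C6 methyl and the face with the two side arms may be incomplete, which would give the C4 epimer. The fallback replaces concerted diimide transfer by surface-catalysed hydrogenation. It sets out from 28 and uses H2 (1 atm) over PtO2 (platinum dioxide) in EtOAc at 0 °C with short contact time; adsorption on the metal should distinguish the two faces more strongly, and O–O hydrogenolysis is the competing process to watch. It comes back to the route at 29 and makes no new compound (F0).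

**Further compounds**
F1 | step 15 | (3S)-2-methyl-5-{[tri(propan-2-yl)silyl]oxy}pent-1-en-3-yl hydroperoxide | OO[C@@H](CCO[Si](C(C)C)(C(C)C)C(C)C)C(C)=C
F2 | step 18 | (3S)-2-methyl-5-{[tri(propan-2-yl)silyl]oxy}pent-1-en-3-yl (6Z,8R,10R)-8,10-dimethyl-18-phenyloctadeca-1,6-dien-8-yl peroxide | C[C@H](CCCCCCCCc1ccccc1)C[C@](OO[C@@H](CCO[Si](C(C)C)(C(C)C)C(C)C)C(C)=C)(C)/C=C\CCCC=C
F0 | step 19 | none | none
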